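Positions are given in germacrane numbering throughout: ring carbons C1–C10, C14 on C10, C15 on C4, lactone carbons C11 (α), C12 (C=O) and C13 (exocyclic CH2) attached at C7, lactone oxygen on C8. Compound numbers are those of the steps below.

## Analysis of the target

Target 33 is a germacranolide: a cyclodeca-1(10),4-diene fused at C7–C8 to an α-methylene-γ-lactone (C12 on O8, C13 exocyclic on C11). Both trisubstituted ring alkenes are ring-cis (C9 cis to C2, C3 cis to C6). The three stereocentres are contiguous, C6 (R), C7 (R) and C8 (S). The tiglate oxygen on C6, C11 on C7 and the lactone oxygen on C8 lie on the same side of the C5–C9 zigzag, so H6/H7 and H7/H8 are anti and the lactone is trans-fused. C14 and C15 are free primary allylic alcohols while the secondary O6 is acylated, so three hydroxyls must be told apart, and O6 and O8 are both γ to C12 and can exchange the lactone. Sensitive groups are the α-methylene lactone (Michael acceptor, prone to move its double bond into the ring in base), the allylic ester at C6 and the 1,5-diene (Cope rearrangement on heating, transannular cyclisation in acid). The hard parts are a ten-membered ring with two cis trisubstituted alkenes, which is poorly suited to closure from an open chain, and the C6–C8 triad with its oxygen discrimination. The feature used is that C9–C10(C14)=C1–C2–C3–C4(C15)=C5–C6, with both alkenes cis, is the skeleton of diene 1 once C6 is bonded to C9. The target ring therefore differs from a commercial eight-membered ring only by C7–C8 inserted between C6 and C9.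

## Retrosynthetic reasoning

33 to 32: the C14–O and C15–O bonds are cut last, back to methyl groups. Leaving both primary alcohols to the final step means they never need protection while O6 is acylated. The forward step must hydroxylate two allylic methyl groups, keep both ring-cis geometries and leave the acrylate and tiglate alkenes alone.

32 to 29 and 30: the ester C–O bond at O6 is cut. Acylation of the free secondary alcohol with tiglic acid 30 retains the C6 configuration, and the same alcohol (or its epimer, with inversion) gives access to 32.

29 to 28 to 23 and 24: the C11–C13 bond is cut to the iminium salt 24. The methylene is put on only after C6 is sp3, because with a C6 ketone the C7–H would be acidified from both sides and the exocyclic alkene would move into the ring. O6 is silylated in 23 so that no alkoxide sits γ to C12 while the lactone enolate is made.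

23 to 22 to 21: the C6–H bond is cut back to the ketone. The ketone is what remains of the enolate handle and is needed until C7 has been functionalised. Reducing it only after the lactone is closed settles the O6/O8 question by timing, since O8 is the only hydroxyl present when the lactone forms. The forward reduction must deliver hydride to one face of C6.

21 to 19 to 16 and 17: the lactone C12–O8 bond and the C7–C11 bond are cut, the latter to the C7 enolate of 16 and bromoacetate 17. An ester tether from O8 carrying the C11 halide would form the same bond, but it was set aside: an acyloxy group on C8 is a good leaving group β to the C7 enolate, and the ester would have to adopt its disfavoured s-cis form to cyclise. With O8 as a silyl ether the enolate is stable, and the lactone closes afterwards.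

16 to 15 to 14 to 13: the C8–O bond is cut back to the C7=C8 enone. C8 is the β-carbon of that enone, so nucleophilic epoxidation followed by reductive cleavage of the C7–O bond puts oxygen on C8 alone. This is the one place where a chiral catalyst acts; C7 and C6 are then set relative to C8.

13 to 12 to 10: the C7=C8 unsaturation is removed. It comes from the regiodefined C6=C7 enol silane by Saegusa oxidation; C7 is the only sp3 α-carbon of 10, so enolisation has one direction.

10 to 7: the C8–C9 bond is cut and C9 is reconnected to C6, which contracts the ten-membered ring to the eight-membered 1-vinyl dienol 7. In the forward sense an alkoxide-driven [1,3] shift moves C9 from C6 to the vinyl terminus. This avoids any medium-ring closure from an open chain and takes both cis alkenes, with C14 and C15, from the starting diene.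

7 to 5 and 6, and 5 to 4 to 2 to 1: the vinyl–C6 bond is cut to dienone 5 and vinylmagnesium bromide 6. A direct allylic oxidation of 1 to 5 would be shorter, but it leaves the choice between the two kinds of ring methylene to the reagent. The sequence epoxide 2, allylic alcohol 4, oxidative transposition fixes the carbonyl position by construction.

## Alternatives that were turned down

Alternative 1: The disconnection is at C7–C11 and C6–O, with the carbocycle still open between C3 and C4. In the forward key step the hydroximoyl chloride A2, an ester of the C8 alcohol, loses HCl to a tertiary amine. The 1,3-dipole so formed adds across the E C6=C7 bond, carbon to C7 and oxygen to C6, closing the lactone and an isoxazoline in the fused bicycle A1. In its favour, one intramolecular step forms the lactone on O8 without any O6/O8 ambiguity, places oxygen on C6 and relates C6, C7 and C8 through the alkene geometry and the tether. C14 and C15 are already oxidised, so no late C–H oxidation is needed. On the stereotriad and on the C14/C15 oxidation level it is stronger than the chosen route. Against it, the isoxazoline must be cleaved to an α-keto lactone whose C7–H is then acidic, and the keto group must be converted to the methylene. The ten-membered ring still has to be closed late between C3 and the C4 vinyl iodide, a medium-ring closure carrying two cis trisubstituted alkenes. A2 itself needs a long stereodefined open-chain synthesis with three protecting groups. The chosen strategy gives instead a ring that is never closed from a chain, both alkene geometries from a commodity diene, and five steps to the ten-membered ketone.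

Alternative 2: The disconnection is the C1=C10 double bond. The phosphonate A4 carries a temporary lactone from C14 to O8, with the phosphonate on C10 and an aldehyde at C1. Under mild amine base with a lithium salt it condenses intramolecularly to the bridged α-alkylidene lactone A3. In its favour, the temporary lactone ties C8 to C10 and allows only the alkylidene geometry that is ring-cis in the ten-membered ring, C14 is already at a usable oxidation level, and C6–C8 are set beforehand by open-chain asymmetric reactions. On alkene geometry by constraint and on C14 it is stronger than the chosen route. Against it, the olefination must form a strained bridged bicycle at high dilution. Afterwards the lactone has to be exchanged: the conjugated C14 lactone is reduced to the diol, the C12 carbinol is unmasked and oxidised, the lactone is re-formed on O8, and methylenation and acylation follow. A4 with three contiguous stereocentres and a cis trisubstituted alkene is itself a long target. The chosen strategy offers a unimolecular ring-forming step without dilution and a much shorter path to the ring, at the price of deferring the C14/C15 oxidation.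

Alternative 3: The disconnection is the C6–C7 bond, traced back to the thirteen-membered diallyl ether A6 in which O links C6 and C13. Lithiation at C6 with an alkyllithium triggers a [2,3] shift: C6 bonds to C7, the O–C13 bond breaks and C11=C13 forms, which contracts the ring to the ten-membered alcohol A5. In its favour, a thirteen-membered ether is easier to close than a ten-membered carbocycle, and ring contraction of this kind is an established way to cyclodecadienes. The C6 hydroxyl emerges free for acylation. C11=C13 and an oxidised C12 arrive together, so the α-methylene lactone needs only oxidation and closure on O8, with no enolate methylenation. C14 and C15 are oxidised from the start. On these points it is stronger than the chosen route. Against it, A6 requires two cis trisubstituted allylic systems, a stereocentre at C8 and a macrocyclic etherification, and so a long linear sequence. Lithiation can occur at C13 as well as C6, a [1,2] shift competes, and the C6/C7 relation to C8 depends on a transition-state preference that is not secured. Four silyl ethers of two kinds must then be told apart. The chosen strategy instead reaches the ring in five steps and brings in chirality with one catalytic step. It is weaker in that it needs a late allylic oxidation and a substrate-controlled reduction at C6.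

Key step: step 5

Remarks on the chemistry:
- Commercial 1,5-dimethylcycloocta-1,5-diene usually contains some 1,6-dimethyl isomer; the route assumes material enriched in the 1,5-isomer by fractional distillation, with the rest removed by chromatography at epoxide 2.
- Compounds 2 to 7 are racemic (one enantiomer drawn); the stereocentre of 7 is destroyed in step 5 and absolute configuration enters in step 8.
- The C6=C7 bond of 9, 11 and 12 and the C7=C8 bond of 13 are drawn ring-cis; the former has no bearing on later steps, the latter only on which catalyst antipode step 8 needs.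

## Steps

Step 1
Reactants: 1 1,5-dimethylcycloocta-1,5-diene
Product: 2 rac-(1R,8S,4Z)-1,5-dimethyl-9-oxabicyclo[6.1.0]non-4-ene (cis-monoepoxide)
Conditions: mCPBA (1.0 equiv), NaHCO3, CH2Cl2, 0 °C
Reagents that add atoms: 3-chloroperoxybenzoic acid (mCPBA), O=C(OO)c1cccc(Cl)c1
Why: Prilezhaev epoxidation; the two trisubstituted alkenes are equivalent, so one equivalent of peracid at 0 °C should give mainly the monoepoxide, and syn addition to the cis alkene gives the cis-epoxide.

Step 2
Reactants: 2 rac-(1R,8S,4Z)-1,5-dimethyl-9-oxabicyclo[6.1.0]non-4-ene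
Product: 4 rac-(2Z,5Z)-1,5-dimethylcycloocta-2,5-dien-1-ol, via trans-hydroxy selenide 3 (not isolated)
Conditions: PhSeSePh (0.55 equiv), NaBH4, EtOH, reflux; then 30% H2O2, pyridine, THF, 0 °C → rt
Reagents that add atoms: none
Why: Phenylselenolate opens the epoxide by SN2 attack at the less substituted carbon, and the selenoxide formed on oxidation undergoes syn elimination, which can only go away from the carbinol carbon because that carbon has no hydrogen. The result is the tertiary allylic alcohol with the new cis alkene next to it.

Step 3
Reactants: 4 rac-(2Z,5Z)-1,5-dimethylcycloocta-2,5-dien-1-ol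
Product: 5 (2Z,6Z)-3,7-dimethylcycloocta-2,6-dien-1-one
Conditions: [C5H5NH][CrO3Cl] (pyridinium chlorochromate, 2 equiv), NaOAc, Celite, CH2Cl2, rt
Reagents that add atoms: none
Why: Babler–Dauben oxidative transposition: the tertiary chromate ester undergoes a [3,3] shift to the secondary allylic chromate, which is oxidised to the enone, so the carbonyl lands on the former alkene terminus and the methyl ends up β. The buffer limits acid-induced migration of the other alkene.

Step 4
Reactants: 5 (2Z,6Z)-3,7-dimethylcycloocta-2,6-dien-1-one; 6 vinylmagnesium bromide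
Product: 7 rac-(2Z,6Z)-1-ethenyl-3,7-dimethylcycloocta-2,6-dien-1-ol
Conditions: CeCl3 (anhydrous), THF, −78 °C; then H2O
Reagents that add atoms: none
Why: Organocerium 1,2-addition to the enone carbonyl; CeCl3 lowers the basicity of the vinyl reagent, which should suppress enolisation at the doubly activated ring methylene between the carbonyl and the second alkene, and conjugate addition.

Step 5
Reactants: 7 rac-(2Z,6Z)-1-ethenyl-3,7-dimethylcycloocta-2,6-dien-1-ol
Product: 10 (2Z,6Z)-3,7-dimethylcyclodeca-2,6-dien-1-one, via potassium alkoxide 8 (not isolated), via potassium enolate 9 (not isolated)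
Conditions: KH (1.5 equiv), 18-crown-6 (1.5 equiv), THF, 0 °C → rt; then pH 7 aqueous buffer, −78 °C
Reagents that add atoms: none
Why: Deprotonation gives alkoxide 8, whose oxyanion strongly weakens the allylic C6–C9 bond; heterolysis gives an allyl anion (C9–C10–C1) still tied through C2–C3 to a cross-conjugated divinyl ketone, and C9 re-adds to the unsubstituted vinyl terminus C8 (net [1,3] shift) to give enolate 9, protonated at C7 on work-up. The closest known reaction type is the alkoxide-accelerated [1,3] sigmatropic two-carbon ring expansion of 1-vinylcycloalk-3-en-1-ols to cycloalk-5-enones; a dienol with a second ring alkene on the other side of the carbinol carbon has not been put through it. The ten-membered ring closes end-on by conjugate addition of C9 to C8, with the C7=C8 acceptor bond inside the new ring (10-endo-trig), while the eight-membered ring opens in the same event, so no medium ring is formed from an open chain. No stereocentre is created and the racemic carbinol centre is destroyed. The step needs C9–C8 bonding rather than C1–C8 bonding (the [3,3] course, which keeps an eight-membered ring) or addition to C4: C9 is the primary, less hindered allyl terminus and starts closest to C8, and C4 is a fully substituted acceptor carbon. It also needs the cis C1=C10 geometry to survive, which the short C2–C3 tether, the contact ion pair and fast recombination should secure.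

Step 6
Reactants: 10 (2Z,6Z)-3,7-dimethylcyclodeca-2,6-dien-1-one
Product: 12 {[(1E,5Z,9Z)-5,9-dimethylcyclodeca-1,5,9-trien-1-yl]oxy}trimethylsilane (enol silane on C6, C6=C7; all three ring alkenes ring-cis), via lithium enolate 11 (not isolated)
Conditions: LiN(iPr)2, THF, −78 °C; then Me3SiCl, Et3N, −78 → 0 °C
Reagents that add atoms: chlorotrimethylsilane, C[Si](C)(C)Cl
Why: Kinetic deprotonation of the enone at its only sp3 α-carbon C7 gives the cross-conjugated enolate, which is silylated on oxygen; isolating 10 first allows any eight-membered by-product of step 5 to be removed.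

Step 7
Reactants: 12 {[(1E,5Z,9Z)-5,9-dimethylcyclodeca-1,5,9-trien-1-yl]oxy}trimethylsilane
Product: 13 (2Z,5Z,9Z)-5,9-dimethylcyclodeca-2,5,9-trien-1-one
Conditions: Pd(OAc)2 (1.05 equiv), MeCN, rt
Reagents that add atoms: none
Why: Saegusa oxidation: divalent palladium forms the C7-bound enolate and syn β-hydride elimination from C8 gives the C7=C8 enone. The ring-cis isomer is expected, since a trans enone beside two cis alkenes would strain the ten-membered ring.

Step 8
Reactants: 13 (2Z,5Z,9Z)-5,9-dimethylcyclodeca-2,5,9-trien-1-one
Product: 14 (1S,10S,3Z,7Z)-4,8-dimethyl-11-oxabicyclo[8.1.0]undeca-3,7-dien-2-one (7,8-epoxide)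
Conditions: 9-amino-9-deoxy-epi-quinine (10 mol %), CF3CO2H (20 mol %), 50% aq. H2O2, 1,4-dioxane, 30 °C
Reagents that add atoms: hydrogen peroxide, OO
Why: Iminium-catalysed asymmetric epoxidation of a cyclic enone: H2O2 adds to C8 of the less substituted enone arm and the β-peroxy enamine closes the epoxide, while the protonated quinuclidine of the catalyst guides the peroxide to one face and so sets C8 (S). The C7 centre is removed again in step 9, and the quinidine-derived pseudo-enantiomer is the catalyst to use should the ring-cis enone show the opposite facial sense; the near-neutral medium avoids base-induced migration of the C7=C8 bond through C9.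

Step 9
Reactants: 14 (1S,10S,3Z,7Z)-4,8-dimethyl-11-oxabicyclo[8.1.0]undeca-3,7-dien-2-one
Product: 15 (2Z,6Z,9S)-9-hydroxy-3,7-dimethylcyclodeca-2,6-dien-1-one (8-hydroxy ketone)
Conditions: SmI2 (2.2 equiv), THF–MeOH, −90 °C
Reagents that add atoms: none
Why: Reductive cleavage of the α-carbon–oxygen bond of an α,β-epoxy ketone by two single-electron transfers (ketyl, then enolate protonated by methanol); the C8–O bond is not touched, so C8 keeps its configuration, and the low temperature spares the remaining enone and avoids dehydration.

Step 10
Reactants: 15 (2Z,6Z,9S)-9-hydroxy-3,7-dimethylcyclodeca-2,6-dien-1-one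
Product: 16 (2Z,6Z,9S)-9-[(tert-butyldimethylsilyl)oxy]-3,7-dimethylcyclodeca-2,6-dien-1-one
Conditions: tBuMe2SiOTf, 2,6-lutidine, CH2Cl2, −78 °C
Reagents that add atoms: tert-butyldimethylsilyl trifluoromethanesulfonate, CC(C)(C)[Si](C)(C)OS(=O)(=O)C(F)(F)F
Why: Silylation of the secondary alcohol under non-eliminating conditions; the silyl ether turns O8 into a poor leaving group so that the C7 enolate can be formed in the next step.

Step 11
Reactants: 16 (2Z,6Z,9S)-9-[(tert-butyldimethylsilyl)oxy]-3,7-dimethylcyclodeca-2,6-dien-1-one; 17 methyl bromoacetate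
Product: 19 methyl 2-[(1R,10S,3Z,7Z)-10-[(tert-butyldimethylsilyl)oxy]-4,8-dimethyl-2-oxocyclodeca-3,7-dien-1-yl]acetate, via lithium enolate 18 (not isolated)
Conditions: LiN(iPr)2, THF, −78 °C; then 17, DMPU, −78 → −40 °C
Reagents that add atoms: none
Why: Kinetic deprotonation can occur only at C7, and the lithium enolate is alkylated by the reactive α-halo ester in an SN2 reaction without β-elimination of the silyloxy group at low temperature. The electrophile should enter anti to the neighbouring silyloxy group, giving C7 (R) with C11 trans to O8; any C7 epimer is funnelled to the same lactone in step 12.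

Step 12
Reactants: 19 methyl 2-[(1R,10S,3Z,7Z)-10-[(tert-butyldimethylsilyl)oxy]-4,8-dimethyl-2-oxocyclodeca-3,7-dien-1-yl]acetate
Product: 21 (7R,8S)-6-oxo-13-norgermacra-1(10),4-dien-12,8-olide (ring alkenes cis, lactone trans-fused), via hydroxy keto ester 20 (not isolated)
Conditions: HF·pyridine, pyridine, THF, 0 °C → rt; then camphorsulfonic acid (10 mol %), CH2Cl2, rt
Reagents that add atoms: none
Why: HF·pyridine removes the silyl ether, and the freed C8 hydroxyl, the only one in the molecule, closes the five-membered lactone on C12 by acyl substitution (5-exo-trig) with loss of methanol, so the 12,8-olide forms without competition from O6. C7 is α to the C6 ketone and can equilibrate through the enol under the acid catalysis to the trans-fused lactone, in which C6, C11, O8 and C9 all lie on the ring periphery; base is avoided because a C7 enolate could expel the C8 oxygen.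

Step 13
Reactants: 21 (7R,8S)-6-oxo-13-norgermacra-1(10),4-dien-12,8-olide
Product: 22 (6R,7S,8S)-6-hydroxy-13-norgermacra-1(10),4-dien-12,8-olide
Conditions: NaBH4, CeCl3·7H2O, MeOH, −78 °C
Reagents that add atoms: none
Why: Luche reduction gives 1,2-reduction of the enone carbonyl and leaves the lactone alone at −78 °C. The small hydride is expected to attack C6 antiperiplanar to the C7–H bond, as in axial attack on a 2-substituted cyclohexanone, which places the new hydroxyl on the ring periphery, trans to C11 (6R).

Step 14
Reactants: 22 (6R,7S,8S)-6-hydroxy-13-norgermacra-1(10),4-dien-12,8-olide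
Product: 23 (6R,7R,8S)-6-(triethylsilyloxy)-13-norgermacra-1(10),4-dien-12,8-olide
Conditions: Et3SiOTf, 2,6-lutidine, CH2Cl2, −78 °C
Reagents that add atoms: triethylsilyl trifluoromethanesulfonate, CC[Si](CC)(CC)OS(=O)(=O)C(F)(F)F
Why: Silylation of the allylic alcohol; it removes the acidic proton before enolate formation and prevents a C6 alkoxide from attacking C12 and shifting the lactone from O8 to O6.

Step 15
Reactants: 23 (6R,7R,8S)-6-(triethylsilyloxy)-13-norgermacra-1(10),4-dien-12,8-olide; 24 N,N-dimethylmethyleneiminium iodide (Eschenmoser's salt, [CH2=NMe2]I)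
Product: 28 (6R,7R,8S)-6-(triethylsilyloxy)germacra-1(10),4,11(13)-trien-12,8-olide, via lithium enolate 25 (not isolated), via Mannich base 26 (not isolated), via ammonium iodide 27 (not isolated)
Conditions: LiN(iPr)2, THF, −78 °C; then 24, −78 → 0 °C; then MeI, MeOH, rt; then aq. NaHCO3, EtOAc, rt
Reagents that add atoms: none
Why: Deprotonation at C11 gives lactone enolate 25, which has no leaving group β to it and undergoes a Mannich reaction with the iminium salt; N-methylation and mild base then eliminate trimethylamine (E1cB) to the exocyclic methylene. The C11 configuration of 26 and 27 is irrelevant, and NaHCO3 is mild enough not to move the double bond into the ring.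

Step 16
Reactants: 28 (6R,7R,8S)-6-(triethylsilyloxy)germacra-1(10),4,11(13)-trien-12,8-olide
Product: 29 (6R,7S,8S)-6-hydroxygermacra-1(10),4,11(13)-trien-12,8-olide
Conditions: HF·pyridine, pyridine, THF, 0 °C
Reagents that add atoms: none
Why: Cleavage of the triethylsilyl ether under buffered, weakly acidic conditions that spare the acrylate, the lactone and the 1,5-diene and do not create an alkoxide at C6.

Step 17
Reactants: 29 (6R,7S,8S)-6-hydroxygermacra-1(10),4,11(13)-trien-12,8-olide; 30 tiglic acid ((E)-2-methylbut-2-enoic acid)
Product: 32 (6R,7R,8S)-6-[(E)-2-methylbut-2-enoyloxy]germacra-1(10),4,11(13)-trien-12,8-olide, via mixed anhydride 31 (not isolated)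
Conditions: 30, 2,4,6-trichlorobenzoyl chloride, Et3N, toluene, rt; then 29, DMAP, toluene, rt
Reagents that add atoms: none
Why: Yamaguchi esterification: the mixed anhydride transfers the tigloyl group through the acylpyridinium ion to the hindered secondary alcohol, with retention at C6 and without change of the E geometry of the acid.

Step 18
Reactants: 32 (6R,7R,8S)-6-[(E)-2-methylbut-2-enoyloxy]germacra-1(10),4,11(13)-trien-12,8-olide
Product: 33 (6R,7R,8S)-14,15-dihydroxy-6-[(E)-2-methylbut-2-enoyloxy]germacra-1(10),4,11(13)-trien-12,8-olide (both ring alkenes ring-cis; the target)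
Conditions: SeO2 (0.5 equiv), tBuOOH (5 equiv), salicylic acid (10 mol %), CH2Cl2, rt
Reagents that add atoms: selenium dioxide, O=[Se]=O; tert-butyl hydroperoxide, CC(C)(C)OO
Why: SeO2 allylic hydroxylation of the two trisubstituted ring alkenes: an ene reaction binds selenium to the CH terminus (C1, C5) and takes a hydrogen from the methyl group, and the [2,3] shift returns the double bond to its place with oxygen on C14 and C15. In a ten-membered ring the allylic ring C–H bonds lie close to the alkene plane while methyl hydrogens are always aligned, and the [2,3] shift puts CH2OH trans to the substituent on the other alkene carbon, which is the ring-cis geometry required. The acrylate and tiglate alkenes are electron-poor and should not react.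

## Compound list

1 | (1Z,5Z)-1,5-dimethylcycloocta-1,5-diene | C/C1=C/CC/C(C)=C\CC1 | starting material
2 | rac-(1R,8S,4Z)-1,5-dimethyl-9-oxabicyclo[6.1.0]non-4-ene | C[C@@]12CC/C=C(C)\CC[C@@H]1O2 | intermediate
3 | rac-(1R,2R,5Z)-1,5-dimethyl-2-(phenylselanyl)cyclooct-5-en-1-ol | C[C@@]1(O)CC/C=C(C)\CC[C@H]1[Se]c2ccccc2 | intermediate (not isolated)
4 | rac-(2Z,5Z)-1,5-dimethylcycloocta-2,5-dien-1-ol | C[C@]1(O)/C=C\C/C(C)=C\CC1 | intermediate
5 | (2Z,6Z)-3,7-dimethylcycloocta-2,6-dien-1-one | O=C1/C=C(C)\CC/C=C(C)\C1 | intermediate
6 | vinylmagnesium bromide | C=C[Mg]Br | starting material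
7 | rac-(2Z,6Z)-1-ethenyl-3,7-dimethylcycloocta-2,6-dien-1-ol | C=C[C@@]1(O)/C=C(C)\CC/C=C(C)\C1 | intermediate
8 | potassium alkoxide of 7 | C=C[C@@]1([O-])/C=C(C)\CC/C=C(C)\C1.[K+] | intermediate (not isolated)
9 | potassium enolate of 10 (O on C6, C6=C7, ring alkenes cis) | C/C1=C/C([O-])=C\CC/C(C)=C\CC1.[K+] | intermediate (not isolated)
10 | (2Z,6Z)-3,7-dimethylcyclodeca-2,6-dien-1-one | C/C1=C/C(=O)CCC/C(C)=C\CC1 | intermediate
11 | lithium enolate of 10 (O on C6, C6=C7) | C/C1=C/C([O-])=C\CC/C(C)=C\CC1.[Li+] | intermediate (not isolated)
12 | {[(1E,5Z,9Z)-5,9-dimethylcyclodeca-1,5,9-trien-1-yl]oxy}trimethylsilane | C/C1=C/C(O[Si](C)(C)C)=C\CC/C(C)=C\CC1 | intermediate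
13 | (2Z,5Z,9Z)-5,9-dimethylcyclodeca-2,5,9-trien-1-one | C/C1=C/C(=O)/C=C\C/C(C)=C\CC1 | intermediate
14 | (1S,10S,3Z,7Z)-4,8-dimethyl-11-oxabicyclo[8.1.0]undeca-3,7-dien-2-one | O1[C@H]2C/C(C)=C\CC/C(C)=C\C(=O)[C@@H]12 | intermediate
15 | (2Z,6Z,9S)-9-hydroxy-3,7-dimethylcyclodeca-2,6-dien-1-one | O[C@H]1C/C(C)=C\CC/C(C)=C\C(=O)C1 | intermediate
16 | (2Z,6Z,9S)-9-[(tert-butyldimethylsilyl)oxy]-3,7-dimethylcyclodeca-2,6-dien-1-one | CC(C)(C)[Si](C)(C)O[C@H]1C/C(C)=C\CC/C(C)=C\C(=O)C1 | intermediate
17 | methyl bromoacetate | COC(=O)CBr | starting material
18 | lithium enolate of 16 (O on C6, C6=C7) | C1/C(C)=C\C([O-])=C/[C@@H](O[Si](C)(C)C(C)(C)C)C/C(C)=C\C1.[Li+] | intermediate (not isolated)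
19 | methyl 2-[(1R,10S,3Z,7Z)-10-[(tert-butyldimethylsilyl)oxy]-4,8-dimethyl-2-oxocyclodeca-3,7-dien-1-yl]acetate | CC(C)(C)[Si](C)(C)O[C@H]1C/C(C)=C\CC/C(C)=C\C(=O)[C@@H]1CC(=O)OC | intermediate
20 | methyl 2-[(1R,10S,3Z,7Z)-10-hydroxy-4,8-dimethyl-2-oxocyclodeca-3,7-dien-1-yl]acetate | O[C@H]1C/C(C)=C\CC/C(C)=C\C(=O)[C@@H]1CC(=O)OC | intermediate (not isolated)
21 | (7R,8S)-6-oxo-13-norgermacra-1(10),4-dien-12,8-olide (ring alkenes cis, trans-fused lactone) | C1C(=O)O[C@H]2C/C(C)=C\CC/C(C)=C\C(=O)[C@H]12 | intermediate
22 | (6R,7S,8S)-6-hydroxy-13-norgermacra-1(10),4-dien-12,8-olide | C1C(=O)O[C@H]2C/C(C)=C\CC/C(C)=C\[C@@H](O)[C@H]12 | intermediate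
23 | (6R,7R,8S)-6-(triethylsilyloxy)-13-norgermacra-1(10),4-dien-12,8-olide | C1C(=O)O[C@H]2C/C(C)=C\CC/C(C)=C\[C@@H](O[Si](CC)(CC)CC)[C@H]12 | intermediate
24 | N,N-dimethylmethyleneiminium iodide (Eschenmoser's salt) | C=[N+](C)C.[I-] | starting material
25 | lithium enolate of 23 (C11=C12–O) | C1=C([O-])O[C@H]2C/C(C)=C\CC/C(C)=C\[C@@H](O[Si](CC)(CC)CC)[C@H]12.[Li+] | intermediate (not isolated)
26 | 11-(dimethylaminomethyl) derivative of 23 (C11 epimers) | CN(C)CC1C(=O)O[C@H]2C/C(C)=C\CC/C(C)=C\[C@@H](O[Si](CC)(CC)CC)[C@H]12 | intermediate (not isolated)
27 | 11-(trimethylammoniomethyl) iodide derived from 26 (C11 epimers) | C[N+](C)(C)CC1C(=O)O[C@H]2C/C(C)=C\CC/C(C)=C\[C@@H](O[Si](CC)(CC)CC)[C@H]12.[I-] | intermediate (not isolated)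
28 | (6R,7R,8S)-6-(triethylsilyloxy)germacra-1(10),4,11(13)-trien-12,8-olide | C=C1C(=O)O[C@H]2C/C(C)=C\CC/C(C)=C\[C@@H](O[Si](CC)(CC)CC)[C@H]12 | intermediate
29 | (6R,7S,8S)-6-hydroxygermacra-1(10),4,11(13)-trien-12,8-olide | C=C1C(=O)O[C@H]2C/C(C)=C\CC/C(C)=C\[C@@H](O)[C@H]12 | intermediate
30 | tiglic acid, (E)-2-methylbut-2-enoic acid | C/C=C(\C)C(=O)O | starting material
31 | (E)-2-methylbut-2-enoic 2,4,6-trichlorobenzoic anhydride | C/C=C(\C)C(=O)OC(=O)c1c(Cl)cc(Cl)cc1Cl | intermediate (not isolated)
32 | (6R,7R,8S)-6-[(E)-2-methylbut-2-enoyloxy]germacra-1(10),4,11(13)-trien-12,8-olide | C=C1C(=O)O[C@H]2C/C(C)=C\CC/C(C)=C\[C@@H](OC(=O)/C(C)=C/C)[C@H]12 | intermediate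
33 | (6R,7R,8S)-14,15-dihydroxy-6-[(E)-2-methylbut-2-enoyloxy]germacra-1(10),4,11(13)-trien-12,8-olide, both ring alkenes ring-cis | C=C1C(=O)O[C@H]2C/C(CO)=C\CC/C(CO)=C\[C@@H](OC(=O)/C(C)=C/C)[C@H]12 | target

## Step count and least certain steps

Total: 18 steps. Longest linear sequence: 18 steps (1 to 33); the route is linear, with 6, 17, 24 and 30 as purchased reagents.

Step 5 (key step). The vinyl terminus may bond to C1 instead of C9 (the [3,3] course, which leaves the ring eight-membered). The allyl anion may rotate before it recombines, with loss of the cis C1=C10 geometry, or the cleaved species may fail to recombine. Fallback: dienol 7 is silylated with 1-(trimethylsilyl)imidazole to its trimethylsilyl ether F1, and F1 is passed through a hot tube (about 300 °C, short contact time, cold trap). This neutral thermal [1,3] silyloxy shift is the known counterpart of the anionic reaction for 1-vinylcycloalk-3-enyl silyl ethers. It gives the ring-expanded enol silane directly, so the fallback sets out from 7 and comes back at 12, and step 6 is not needed.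

Step 8. Facial discrimination at C8 may be poor on a flexible ten-membered enone, the other enone arm may be epoxidised, or the amine may move the C7=C8 bond through the doubly allylic C9. Fallback: trienone 13 is treated with B2pin2, CuCl, NaOtBu, a chiral ferrocenyl bisphosphine of the Josiphos type and MeOH in THF. This copper-catalysed asymmetric conjugate borylation gives the β-boryl ketone F2, whose C–B bond is oxidised with retention by NaBO3·4H2O. The fallback sets out from 13 and comes back at 15, replacing steps 8 and 9.

Step 12. The C8 oxygen may be lost by β-elimination from the C7 enol or enolate of the β-acyloxy ketone, or the C7 epimers may not converge fully on the trans-fused lactone. Fallback: the lactone is closed only after C6 has been reduced, with two different silyl groups keeping O6 and O8 apart. Hydroxy ketone 15 is converted with Et3SiOTf to the triethylsilyl ether F3. F3 is alkylated at C7 with tert-butyl bromoacetate to the keto ester F4, whose C7 epimers can be separated or equilibrated at a stage where only a silyloxide could leave. Luche reduction gives the alcohol F5, in which the tert-butyl ester does not close onto O6, and tBuMe2SiOTf gives the bis-silyl ether F6. Pyridinium p-toluenesulfonate in MeOH removes the triethylsilyl group selectively, and camphorsulfonic acid closes the lactone on O8 to the silyloxy lactone F7. Methylenation as in step 15 gives the methylene lactone F8, and HF·pyridine frees O6. The fallback sets out from 15 and comes back at 29.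

Step 13. Hydride may be delivered to the other face of C6. Fallback: the route is made convergent in the C6 configuration. The 6-epimeric alcohol F9 formed from 21 is carried through the chemistry of steps 14 to 16 as its triethylsilyl ether F10, the methylene lactone F11 and the free alcohol F12. F12 is then esterified with tiglic acid 30 under Mitsunobu conditions (PPh3, diisopropyl azodicarboxylate), which inverts C6. The fallback sets out from 21 and comes back at 32.

Step 18. Ring methylenes C9 or C3 may be oxidised in place of the methyl groups, the reaction at C4=C5 may be slow because of the neighbouring ester, and the new alcohols may be over-oxidised to enals. Fallback: the hydroxylation is moved ahead of the acylation. Alcohol 29, with its free hydroxyl next to C5, is treated with SeO2 and tBuOOH to give the triol F13. The two primary alcohols are silylated selectively with tBuMe2SiCl and imidazole at low temperature to the bis-silyl ether F14. Yamaguchi esterification with 30 gives the tiglate F15, and HF·pyridine removes both silyl groups. The fallback sets out from 29 and comes back at 33, and regioisomers can be removed at F13.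

## Further compounds

F1 | step 5 | rac-{[(2Z,6Z)-1-ethenyl-3,7-dimethylcycloocta-2,6-dien-1-yl]oxy}trimethylsilane | C=C[C@@]1(O[Si](C)(C)C)/C=C(C)\CC/C=C(C)\C1
F2 | step 8 | (2Z,6Z,9S)-3,7-dimethyl-9-(4,4,5,5-tetramethyl-1,3,2-dioxaborolan-2-yl)cyclodeca-2,6-dien-1-one | CC1(C)OB(OC1(C)C)[C@H]1C/C(C)=C\CC/C(C)=C\C(=O)C1
F3 | step 12 | (2Z,6Z,9S)-3,7-dimethyl-9-(triethylsilyloxy)cyclodeca-2,6-dien-1-one | CC[Si](CC)(CC)O[C@H]1C/C(C)=C\CC/C(C)=C\C(=O)C1
F4 | step 12 | tert-butyl 2-[(1R,10S,3Z,7Z)-4,8-dimethyl-2-oxo-10-(triethylsilyloxy)cyclodeca-3,7-dien-1-yl]acetate | CC[Si](CC)(CC)O[C@H]1C/C(C)=C\CC/C(C)=C\C(=O)[C@@H]1CC(=O)OC(C)(C)C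
F5 | step 12 | tert-butyl 2-[(1S,2R,10S,3Z,7Z)-2-hydroxy-4,8-dimethyl-10-(triethylsilyloxy)cyclodeca-3,7-dien-1-yl]acetate | CC[Si](CC)(CC)O[C@H]1C/C(C)=C\CC/C(C)=C\[C@@H](O)[C@@H]1CC(=O)OC(C)(C)C
F6 | step 12 | tert-butyl 2-[(1R,2R,10S,3Z,7Z)-2-[(tert-butyldimethylsilyl)oxy]-4,8-dimethyl-10-(triethylsilyloxy)cyclodeca-3,7-dien-1-yl]acetate | CC[Si](CC)(CC)O[C@H]1C/C(C)=C\CC/C(C)=C\[C@@H](O[Si](C)(C)C(C)(C)C)[C@@H]1CC(=O)OC(C)(C)C
F7 | step 12 | (6R,7R,8S)-6-[(tert-butyldimethylsilyl)oxy]-13-norgermacra-1(10),4-dien-12,8-olide | C1C(=O)O[C@H]2C/C(C)=C\CC/C(C)=C\[C@@H](O[Si](C)(C)C(C)(C)C)[C@H]12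
F8 | step 12 | (6R,7R,8S)-6-[(tert-butyldimethylsilyl)oxy]germacra-1(10),4,11(13)-trien-12,8-olide | C=C1C(=O)O[C@H]2C/C(C)=C\CC/C(C)=C\[C@@H](O[Si](C)(C)C(C)(C)C)[C@H]12
F9 | step 13 | (6S,7S,8S)-6-hydroxy-13-norgermacra-1(10),4-dien-12,8-olide | C1C(=O)O[C@H]2C/C(C)=C\CC/C(C)=C\[C@H](O)[C@H]12
F10 | step 13 | (6S,7R,8S)-6-(triethylsilyloxy)-13-norgermacra-1(10),4-dien-12,8-olide | C1C(=O)O[C@H]2C/C(C)=C\CC/C(C)=C\[C@H](O[Si](CC)(CC)CC)[C@H]12
F11 | step 13 | (6S,7R,8S)-6-(triethylsilyloxy)germacra-1(10),4,11(13)-trien-12,8-olide | C=C1C(=O)O[C@H]2C/C(C)=C\CC/C(C)=C\[C@H](O[Si](CC)(CC)CC)[C@H]12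
F12 | step 13 | (6S,7S,8S)-6-hydroxygermacra-1(10),4,11(13)-trien-12,8-olide | C=C1C(=O)O[C@H]2C/C(C)=C\CC/C(C)=C\[C@H](O)[C@H]12
F13 | step 18 | (6R,7S,8S)-6,14,15-trihydroxygermacra-1(10),4,11(13)-trien-12,8-olide | C=C1C(=O)O[C@H]2C/C(CO)=C\CC/C(CO)=C\[C@@H](O)[C@H]12
F14 | step 18 | (6R,7S,8S)-14,15-bis[(tert-butyldimethylsilyl)oxy]-6-hydroxygermacra-1(10),4,11(13)-trien-12,8-olide | C=C1C(=O)O[C@H]2C/C(CO[Si](C)(C)C(C)(C)C)=C\CC/C(CO[Si](C)(C)C(C)(C)C)=C\[C@@H](O)[C@H]12
F15 | step 18 | (6R,7R,8S)-14,15-bis[(tert-butyldimethylsilyl)oxy]-6-[(E)-2-methylbut-2-enoyloxy]germacra-1(10),4,11(13)-trien-12,8-olide | C=C1C(=O)O[C@H]2C/C(CO[Si](C)(C)C(C)(C)C)=C\CC/C(CO[Si](C)(C)C(C)(C)C)=C\[C@@H](OC(=O)/C(C)=C/C)[C@H]12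
A1 | alternative 1 | fused lactone–isoxazoline (C12 lactone on O8, isoxazoline N on C11 and O on C6; C4 vinyl iodide, C3 p-methoxybenzyl ether, C14 and C15 tert-butyldimethylsilyl ethers) | O=C1O[C@@H](C/C(CO[Si](C)(C)C(C)(C)C)=C\CCOCc3ccc(OC)cc3)[C@H]2C1=NO[C@@H]2/C=C(\I)CO[Si](C)(C)C(C)(C)C
A2 | alternative 1 | open-chain (Z)-2-chloro-2-(hydroxyimino)acetate of the C8 alcohol (E C6=C7, C4 vinyl iodide, C3 p-methoxybenzyl ether, C14 and C15 tert-butyldimethylsilyl ethers) | O/N=C(\Cl)C(=O)O[C@@H](C/C(CO[Si](C)(C)C(C)(C)C)=C\CCOCc1ccc(OC)cc1)/C=C/C=C(\I)CO[Si](C)(C)C(C)(C)C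
A3 | alternative 2 | ten-membered ring bridged by the C14–O8 α-alkylidene lactone (6-triethylsilyloxy, 15-tert-butyldimethylsilyloxy, C7 carrying CH2CH2O-p-methoxybenzyl) | O=C1O[C@H]2C/C1=C\CC/C(CO[Si](C)(C)C(C)(C)C)=C\[C@@H](O[Si](CC)(CC)CC)[C@@H]2CCOCc1ccc(OC)cc1
A4 | alternative 2 | open-chain α-(diethoxyphosphoryl)-γ-lactone aldehyde (C14 lactone on O8, phosphonate on C10, C1 aldehyde, 6-triethylsilyloxy, 15-tert-butyldimethylsilyloxy, C7 carrying CH2CH2O-p-methoxybenzyl) | O=C1O[C@@H](CC1P(=O)(OCC)OCC)[C@@H](CCOCc1ccc(OC)cc1)[C@H](O[Si](CC)(CC)CC)/C=C(/CO[Si](C)(C)C(C)(C)C)CCC=O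
A5 | alternative 3 | ten-membered homoallylic alcohol (free 6-hydroxyl, C7 carrying the 3-(triethylsilyloxy)prop-1-en-2-yl group, 8-triethylsilyloxy, 14,15-bis(tert-butyldimethylsilyloxy)) | C=C(CO[Si](CC)(CC)CC)[C@@H]1[C@@H](O[Si](CC)(CC)CC)C/C(CO[Si](C)(C)C(C)(C)C)=C\CC/C(CO[Si](C)(C)C(C)(C)C)=C\[C@H]1O
A6 | alternative 3 | thirteen-membered diallyl ether (O between C6 and C13; 12- and 8-triethylsilyloxy, 14,15-bis(tert-butyldimethylsilyloxy)) | O1C/C(CO[Si](CC)(CC)CC)=C/[C@@H](O[Si](CC)(CC)CC)C/C(CO[Si](C)(C)C(C)(C)C)=C\CC/C(CO[Si](C)(C)C(C)(C)C)=C\C1
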